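## Retrosynthetic overview
1. Target ⇒ tricyclic 8-alcohol carrying a 15-O-TBDPS group. The 8-isobutyrate and the free 15-OH are installed last.
2. Third ring (furanone, O bridge C3–C10) ⇒ ten-membered 2-yne lactone. The C1 carbinol is oxidised, then 10-OH attacks C3 across the ring. The alkyne stands in for the 3-ketone of the biogenetic 3,10-hemiketal.
3. First ring (carbocycle) and second ring (6,12-lactone) ⇒ linear C15 chain. The C6–C7 bond, the one formed when farnesyl diphosphate closes to germacrene, is made by allylchromium addition to an enal. O6–C12 lactonisation follows in the same flask.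
4. Linear chain ⇒ C3–C4 Sonogashira union of a (Z)-iodoenal (C4–C6, C15, from but-2-yne-1,4-diol) with an alkynyl carbinol (C1–C3, C7–C14).
5. Alkynyl carbinol ⇒ (R)-linalool (supplies C10), L-proline aminoxylation (sets C8) and a silyl-bearing Wittig reagent (C11–C13).

Assumption: commercial (R)-(−)-linalool of high ee is used, positions carry germacrane numbering (C1–C15), and the epimers at C1 (later a ketone), at the lactol carbon and at the brominated C7 are carried as mixtures.

## Route

Step 1
Reactants: 1 but-2-yne-1,4-diol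
Product: 2 4-[(tert-butyldiphenylsilyl)oxy]but-2-yn-1-ol
Conditions: TBDPSCl (0.33 equiv), imidazole, DMF, 0 °C to rt; excess diol washed out with water
Reagents that add atoms: tert-butyl(chloro)diphenylsilane, CC(C)(C)[Si](Cl)(c1ccccc1)c1ccccc1
Why: Silyl ether formation on a three-fold excess of the cheap symmetrical diol gives mainly the mono-ether, and the acid-stable TBDPS group is chosen because it must outlast the later acidic removal of TMS and TES groups, no stereocentre being formed.

Step 2
Reactants: 2 4-[(tert-butyldiphenylsilyl)oxy]but-2-yn-1-ol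
Product: 4 (Z)-4-[(tert-butyldiphenylsilyl)oxy]-3-iodobut-2-en-1-ol, via cyclic sodium alkenylaluminate 3 (not isolated)
Conditions: NaAlH2(OCH2CH2OMe)2 (1.1 equiv), THF, 0 °C; then I2, −78 °C to 0 °C
Reagents that add atoms: iodine, II
Why: Hydroxyl-directed trans-hydroalumination of the propargylic alcohol places aluminium on the distal alkyne carbon inside a five-membered chelate, and iodinolysis with retention gives only the Z-iodide (I cis to CH2OH), which fixes the C4=C5 geometry of the target.

Step 3
Reactants: 4 (Z)-4-[(tert-butyldiphenylsilyl)oxy]-3-iodobut-2-en-1-ol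
Product: 5 (Z)-4-[(tert-butyldiphenylsilyl)oxy]-3-iodobut-2-enal
Conditions: MnO2 (15 equiv), CH2Cl2, rt, dark
Reagents that add atoms: none
Why: MnO2 oxidation of the allylic alcohol is neutral and heterogeneous, so the β-iodoenal keeps its Z geometry and the silyl ether survives.

Step 4
Reactants: 6 methyl (triphenylphosphoranylidene)acetate
Product: 8 methyl 2-(triphenylphosphoranylidene)-3-(trimethylsilyl)propanoate, via phosphonium iodide 7 (not isolated)
Conditions: ICH2SiMe3 (1.2 equiv), MeCN, 80 °C; then 1 M aq NaOH, CH2Cl2, 0 °C, 5 min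
Reagents that add atoms: (iodomethyl)trimethylsilane, C[Si](C)(C)CI
Why: C-alkylation of the stabilised ylide by the SN2-active α-silyl iodide, followed by fast deprotonation of the acidic phosphonium salt, gives the substituted stabilised Wittig reagent that carries C11, C12, C13 and the silyl group.

Step 5
Reactants: 9 (R)-(−)-linalool
Product: 10 (R)-linalool triethylsilyl ether
Conditions: TESOTf (1.2 equiv), 2,6-lutidine, CH2Cl2, 0 °C
Reagents that add atoms: triethylsilyl trifluoromethanesulfonate, CC[Si](CC)(CC)OS(=O)(=O)C(F)(F)F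
Why: Silyl triflate silylation is the standard way to cap a hindered tertiary allylic alcohol and it prevents lactol formation after the cleavage, while the 10R stereocentre comes from the chiral pool and is not touched.

Step 6
Reactants: 10 (R)-linalool triethylsilyl ether
Product: 12 (2R)-2-methyl-2-[(triethylsilyl)oxy]pentanedial, via bis-ozonide 11 (not isolated)
Conditions: O3, CH2Cl2, −78 °C until blue; then Me2S, −78 °C to rt
Reagents that add atoms: ozone, [O-][O+]=O
Why: Exhaustive ozonolysis with reductive work-up cleaves both alkenes at once and gives an unhindered enolisable C7 aldehyde beside a non-enolisable neopentyl-type C1 aldehyde, which differ enough in reactivity to be addressed separately, and the quaternary C10 cannot epimerise.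

Step 7
Reactants: 12 (2R)-2-methyl-2-[(triethylsilyl)oxy]pentanedial; 8 methyl 2-(triphenylphosphoranylidene)-3-(trimethylsilyl)propanoate
Product: 15 methyl (Z)-3-{(2R,4R)-5-hydroxy-4-methyl-4-[(triethylsilyl)oxy]oxolan-2-yl}-2-[(trimethylsilyl)methyl]prop-2-enoate, via aminoxy dialdehyde 13 (not isolated), via aminoxy enoate 14 (not isolated)
Conditions: L-proline (20 mol %), PhNO (1.0 equiv, slow addition), DMSO, rt; then 8 (1.3 equiv), CH2Cl2, 0 °C to rt; then Cu(OAc)2 (30 mol %), MeOH, rt
Reagents that add atoms: nitrosobenzene, O=Nc1ccccc1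
Why: Proline enamine catalysis (α-aminoxylation) can engage only the enolisable C7 aldehyde, and natural L-proline delivers oxygen through its hydrogen-bonded transition state to set 8R under catalyst control; the sensitive α-oxy aldehyde is trapped in situ by a Wittig reaction that the bulky ylide performs only at the unhindered aldehyde (either alkene isomer is usable later), and copper-catalysed N–O cleavage frees the 8-OH, which rests as the lactol on C1.

Step 8
Reactants: 15 methyl (Z)-3-{(2R,4R)-5-hydroxy-4-methyl-4-[(triethylsilyl)oxy]oxolan-2-yl}-2-[(trimethylsilyl)methyl]prop-2-enoate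
Product: 16 methyl (2Z,4R,6R)-4,7-dihydroxy-6-methyl-6-[(triethylsilyl)oxy]-2-[(trimethylsilyl)methyl]non-2-en-8-ynoate (C7 epimers)
Conditions: HC≡CMgBr (4 equiv), THF, 0 °C to rt; water quench
Reagents that add atoms: ethynylmagnesium bromide, C#C[Mg]Br
Why: Grignard addition to the ring-opened lactol (the first equivalent deprotonates it) installs C2 and C3, the weakly nucleophilic alkynyl Grignard reagent leaves the hindered conjugated ester alone, and the new carbinol epimers are inconsequential because C1 ends as a ketone.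

Step 9
Reactants: 16 methyl (2Z,4R,6R)-4,7-dihydroxy-6-methyl-6-[(triethylsilyl)oxy]-2-[(trimethylsilyl)methyl]non-2-en-8-ynoate; 5 (Z)-4-[(tert-butyldiphenylsilyl)oxy]-3-iodobut-2-enal
Product: 17 methyl (2Z,4R,6R,10E)-10-{[(tert-butyldiphenylsilyl)oxy]methyl}-4,7-dihydroxy-6-methyl-12-oxo-6-[(triethylsilyl)oxy]-2-[(trimethylsilyl)methyl]dodeca-2,10-dien-8-ynoate (CHO cis to the alkyne)
Conditions: PdCl2(PPh3)2 (3 mol %), CuI (6 mol %), Et3N (3 equiv), THF, rt
Reagents that add atoms: none
Why: Sonogashira coupling (zerovalent palladium plus copper acetylide) of the vinylogous acyl iodide runs at room temperature with retention of the alkene geometry and tolerates the free hydroxyls, the allylsilane and the enal, so the whole C15 chain is assembled without touching a stereocentre.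

Step 10
Reactants: 17 linear enynal allylsilane diol
Product: 19 methyl (4R,6R,10E)-3-bromo-10-{[(tert-butyldiphenylsilyl)oxy]methyl}-6-methyl-2-methylidene-12-oxo-6-[(triethylsilyl)oxy]-4,7-bis[(trimethylsilyl)oxy]dodec-10-en-8-ynoate (C3/C7 epimers), via bis-TMS ether 18 (not isolated)
Conditions: N,O-bis(trimethylsilyl)acetamide (1.5 equiv), CH2Cl2, rt; then NBS (1.05 equiv), −78 °C to −20 °C, dark; short silica pad, used at once
Reagents that add atoms: N,O-bis(trimethylsilyl)acetamide, CC(=N[Si](C)(C)C)O[Si](C)(C)C; N-bromosuccinimide, O=C1CCC(=O)N1Br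
Why: Silylation turns the 1- and 8-hydroxyls into non-chelating poor leaving groups, and electrophilic bromodesilylation (SE2' attack of the bromonium source at C7 with loss of Me3Si from C13) converts both alkene isomers of the robust allylsilane into the allylic bromide without any hydroxyl activation, the new C7 centre being erased again in the next step.

Step 11
Reactants: 19 linear enynal allylic bromide
Product: 22 (6R,7R,8R,10R)-15-[(tert-butyldiphenylsilyl)oxy]-1,8,10-trihydroxygermacra-4,11(13)-dien-2-yn-12,6-olide (C3 cis to C6 on C4=C5; C1 epimers), via allylchromium dichloride 20 (not isolated), via persilylated macrolactone 21 (not isolated)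
Conditions: CrCl2 (10 equiv), degassed THF–DMF 4:1, rt, 19 added by syringe pump over 12 h (final 1 mM); aqueous work-up; then 1 M HCl–THF, rt
Reagents that add atoms: none
Why: In this Nozaki–Hiyama-type macrocyclic allylation two equivalents of divalent chromium turn the bromide into the equilibrating (E)-σ-allyl species of trivalent chromium, which adds through C7 to the enal carbonyl in a chair transition state (6,7-anti, hence the trans-lactone) on the alkene face anti to C9, with H8 eclipsing the double bond and the silyloxy group outside (6R and 7R follow from 8R); the rigid Z-enyne holds the chain ends together much as the folded farnesyl chain is held, its linear C1–C4 unit spans about the same distance as the later trans C2=C3 enol ether, the chromium alkoxide then closes the lactone on the methyl ester, and dilute acid strips TMS and TES but not TBDPS.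

Step 12
Reactants: 22 ten-membered 2-yne triol lactone
Product: 24 (6R,7R,8R,10R)-15-[(tert-butyldiphenylsilyl)oxy]-3,10-epoxy-8-hydroxy-1-oxogermacra-2,4Z,11(13)-trien-12,6-olide, via macrocyclic ynone 23 (not isolated)
Conditions: MnO2 (20 equiv), CH2Cl2, rt; filter; then Ph3PAuNTf2 (5 mol %), CH2Cl2, rt
Reagents that add atoms: none
Why: MnO2 oxidises only the propargylic C1 carbinol (the 8-OH is no longer allylic and the 10-OH is tertiary), and the cationic gold complex activates the bent ynone for transannular 5-endo-dig oxa-Michael cyclisation of 10-OH onto C3; this is the alkyne equivalent of the biogenetic 3,10-hemiketalisation and dehydration, it forms the 3(2H)-furanone, and it leaves 10R intact because no bond at C10 is broken.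

Step 13
Reactants: 24 tricyclic 8-alcohol
Product: 25 (6R,7R,8R,10R)-15-[(tert-butyldiphenylsilyl)oxy]-3,10-epoxy-8-(isobutyryloxy)-1-oxogermacra-2,4Z,11(13)-trien-12,6-olide
Conditions: isobutyric anhydride (3 equiv), DMAP (0.2 equiv), pyridine–CH2Cl2, 0 °C to rt
Reagents that add atoms: isobutyric anhydride, CC(C)C(=O)OC(=O)C(C)C
Why: DMAP-catalysed acyl transfer finds a single free hydroxyl, so the 8β-isobutyrate forms with retention at C8, and placing the acylation after ring closure keeps a good leaving group away from the allylmetal stage.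

Step 14
Reactants: 25 silylated 8-isobutyrate
Product: 26 (6R,7R,8R,10R)-3,10-epoxy-15-hydroxy-8-(isobutyryloxy)-1-oxogermacra-2,4Z,11(13)-trien-12,6-olide (CNP0176924.3)
Conditions: HF·pyridine, pyridine, THF, 0 °C to rt
Reagents that add atoms: none
Why: Fluoride-driven Si–O cleavage under buffered, mildly acidic conditions frees the primary allylic 15-OH without the basic conditions that would add to the α-methylene lactone or move the ester, and no stereocentre is affected.

## Compound list
1 | but-2-yne-1,4-diol | OCC#CCO | starting material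
2 | 4-[(tert-butyldiphenylsilyl)oxy]but-2-yn-1-ol | OCC#CCO[Si](c1ccccc1)(c1ccccc1)C(C)(C)C | intermediate
3 | cyclic sodium alkenylaluminate (five-membered O–Al–C chelate, two 2-methoxyethoxy ligands) | [Na+].COCCO[Al-]1(OCCOC)OCC=C1CO[Si](c1ccccc1)(c1ccccc1)C(C)(C)C | intermediate
4 | (Z)-4-[(tert-butyldiphenylsilyl)oxy]-3-iodobut-2-en-1-ol | OC/C=C(/CO[Si](c1ccccc1)(c1ccccc1)C(C)(C)C)I | intermediate
5 | (Z)-4-[(tert-butyldiphenylsilyl)oxy]-3-iodobut-2-enal | O=C/C=C(/CO[Si](c1ccccc1)(c1ccccc1)C(C)(C)C)I | intermediate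
6 | methyl (triphenylphosphoranylidene)acetate | COC(=O)C=P(c1ccccc1)(c1ccccc1)c1ccccc1 | starting material
7 | [1-methoxy-1-oxo-3-(trimethylsilyl)propan-2-yl]triphenylphosphonium iodide | COC(=O)C(C[Si](C)(C)C)[P+](c1ccccc1)(c1ccccc1)c1ccccc1.[I-] | intermediate
8 | methyl 2-(triphenylphosphoranylidene)-3-(trimethylsilyl)propanoate | COC(=O)C(C[Si](C)(C)C)=P(c1ccccc1)(c1ccccc1)c1ccccc1 | intermediate
9 | (R)-(−)-linalool, (3R)-3,7-dimethylocta-1,6-dien-3-ol | C=C[C@](C)(O)CCC=C(C)C | starting material
10 | (R)-linalool triethylsilyl ether | C=C[C@](C)(O[Si](CC)(CC)CC)CCC=C(C)C | intermediate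
11 | bis(1,2,4-trioxolane) of 10 (ozonide carbons unassigned) | C1(OCOO1)[C@](C)(O[Si](CC)(CC)CC)CCC1OC(C)(C)OO1 | intermediate
12 | (2R)-2-methyl-2-[(triethylsilyl)oxy]pentanedial | O=C[C@](C)(O[Si](CC)(CC)CC)CCC=O | intermediate
13 | (2R,4R)-2-methyl-4-[(phenylamino)oxy]-2-[(triethylsilyl)oxy]pentanedial | O=C[C@](C)(O[Si](CC)(CC)CC)C[C@@H](ONc1ccccc1)C=O | intermediate
14 | methyl (2Z,4R,6R)-6-methyl-7-oxo-4-[(phenylamino)oxy]-6-[(triethylsilyl)oxy]-2-[(trimethylsilyl)methyl]hept-2-enoate | O=C[C@](C)(O[Si](CC)(CC)CC)C[C@@H](ONc1ccccc1)/C=C(/C(=O)OC)C[Si](C)(C)C | intermediate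
15 | methyl (Z)-3-{(2R,4R)-5-hydroxy-4-methyl-4-[(triethylsilyl)oxy]oxolan-2-yl}-2-[(trimethylsilyl)methyl]prop-2-enoate (anomers) | OC1[C@](C)(O[Si](CC)(CC)CC)C[C@@H](O1)/C=C(/C(=O)OC)C[Si](C)(C)C | intermediate
16 | methyl (2Z,4R,6R)-4,7-dihydroxy-6-methyl-6-[(triethylsilyl)oxy]-2-[(trimethylsilyl)methyl]non-2-en-8-ynoate (C7 epimers) | C#CC(O)[C@](C)(O[Si](CC)(CC)CC)C[C@@H](O)/C=C(/C(=O)OC)C[Si](C)(C)C | intermediate
17 | linear enynal allylsilane diol (full name in step 9) | O=C/C=C(/CO[Si](c1ccccc1)(c1ccccc1)C(C)(C)C)C#CC(O)[C@](C)(O[Si](CC)(CC)CC)C[C@@H](O)/C=C(/C(=O)OC)C[Si](C)(C)C | intermediate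
18 | 1,8-bis(trimethylsilyl) ether of 17 (germacrane positions) | O=C/C=C(/CO[Si](c1ccccc1)(c1ccccc1)C(C)(C)C)C#CC(O[Si](C)(C)C)[C@](C)(O[Si](CC)(CC)CC)C[C@@H](O[Si](C)(C)C)/C=C(/C(=O)OC)C[Si](C)(C)C | intermediate
19 | linear enynal allylic bromide, Br on C7, C11=C13 methylidene (full name in step 10) | O=C/C=C(/CO[Si](c1ccccc1)(c1ccccc1)C(C)(C)C)C#CC(O[Si](C)(C)C)[C@](C)(O[Si](CC)(CC)CC)C[C@@H](O[Si](C)(C)C)C(Br)C(=C)C(=O)OC | intermediate
20 | (E)-σ-allylchromium dichloride derived from 19 (Cr on C13, C8 trans to CH2Cr) | O=C/C=C(/CO[Si](c1ccccc1)(c1ccccc1)C(C)(C)C)C#CC(O[Si](C)(C)C)[C@](C)(O[Si](CC)(CC)CC)C[C@@H](O[Si](C)(C)C)/C=C(/C[Cr](Cl)Cl)C(=O)OC | intermediate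
21 | (6R,7S,8R,10R)-15-[(tert-butyldiphenylsilyl)oxy]-10-[(triethylsilyl)oxy]-1,8-bis[(trimethylsilyl)oxy]germacra-4,11(13)-dien-2-yn-12,6-olide | C=C1C(=O)O[C@@H]2/C=C(/CO[Si](c3ccccc3)(c3ccccc3)C(C)(C)C)C#CC(O[Si](C)(C)C)[C@](C)(O[Si](CC)(CC)CC)C[C@@H](O[Si](C)(C)C)[C@@H]12 | intermediate
22 | (6R,7R,8R,10R)-15-[(tert-butyldiphenylsilyl)oxy]-1,8,10-trihydroxygermacra-4,11(13)-dien-2-yn-12,6-olide (C1 epimers) | C=C1C(=O)O[C@@H]2/C=C(/CO[Si](c3ccccc3)(c3ccccc3)C(C)(C)C)C#CC(O)[C@](C)(O)C[C@@H](O)[C@@H]12 | intermediate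
23 | (6R,7R,8R,10R)-15-[(tert-butyldiphenylsilyl)oxy]-8,10-dihydroxy-1-oxogermacra-4,11(13)-dien-2-yn-12,6-olide | C=C1C(=O)O[C@@H]2/C=C(/CO[Si](c3ccccc3)(c3ccccc3)C(C)(C)C)C#CC(=O)[C@](C)(O)C[C@@H](O)[C@@H]12 | intermediate
24 | (6R,7R,8R,10R)-15-[(tert-butyldiphenylsilyl)oxy]-3,10-epoxy-8-hydroxy-1-oxogermacra-2,4Z,11(13)-trien-12,6-olide | C=C1C(=O)O[C@@H]2/C=C(/CO[Si](c4ccccc4)(c4ccccc4)C(C)(C)C)C3=CC(=O)[C@@](C)(C[C@@H](O)[C@@H]12)O3 | intermediate
25 | (6R,7R,8R,10R)-15-[(tert-butyldiphenylsilyl)oxy]-3,10-epoxy-8-(isobutyryloxy)-1-oxogermacra-2,4Z,11(13)-trien-12,6-olide | C=C1C(=O)O[C@@H]2/C=C(/CO[Si](c4ccccc4)(c4ccccc4)C(C)(C)C)C3=CC(=O)[C@@](C)(C[C@@H](OC(=O)C(C)C)[C@@H]12)O3 | intermediate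
26 | (6R,7R,8R,10R)-3,10-epoxy-15-hydroxy-8-(isobutyryloxy)-1-oxogermacra-2,4Z,11(13)-trien-12,6-olide (CNP0176924.3) | C=C1C(=O)O[C@@H]2/C=C(/CO)C3=CC(=O)[C@@](C)(C[C@@H](OC(=O)C(C)C)[C@@H]12)O3 | target

## Step count and risks

Total step count: 14.
Longest linear sequence: 10 steps (steps 5–14, from (R)-linalool).

**Step 11** (closure of the ten-membered enyne ring). The ring closure may lose to reduction, dimerisation or 1,4-elimination of the 8-silyloxy group, and the 6,7-anti and 7,8 selectivity is argued from models only. The fallback sets out from 17 and comes back at 24. It keeps the same bonds but changes the order of ring formation, so that chromium no longer has to close a ring that holds an alkyne.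
- TESCl and imidazole at −20 °C cap the less hindered 8-OH to give the 8-O-TES ether F1. This is needed because the 8-OH is still allylic in the open chain.
- MnO2 gives the open-chain ynone F2.
- AcOH–THF–H2O removes both TES groups to give the dihydroxy ynone F3. Under the same acid catalysis this closes by 5-endo-dig oxa-Michael addition to the open-chain furanone F4.
- N,O-bis(trimethylsilyl)acetamide gives its 8-O-TMS ether F5, and NBS gives the allylic bromide F6.
- CrCl2 under high dilution forms the allylchromium species F7. Its only reactive carbonyl partner is the enal, because the furanone carbonyl is a vinylogous ester. C6–C7 closure and lactonisation give the 8-O-TMS tricycle F8.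
- Dilute HCl then delivers 24.

**Step 7** (three operations in one flask on a dialdehyde). The C1 aldehyde may interfere, the bulky ylide may be slow, and the α-oxy aldehyde may oligomerise. The fallback sets out from 10 and comes back at 15. It avoids the dialdehyde by cleaving the two alkenes one after the other.
- One equivalent of O3 in CH2Cl2–pyridine at −78 °C cleaves only the trisubstituted alkene to give the vinyl aldehyde F9.
- L-proline and PhNO give the aminoxy aldehyde F10, ylide 8 gives the aminoxy enoate F11, and Cu(OAc)2 in MeOH gives the hydroxy enoate F12. Each can now be purified because no second aldehyde is present.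
- OsO4 (cat.), NaIO4 and 2,6-lutidine then cleave the remaining monosubstituted vinyl group in preference to the electron-poor trisubstituted enoate. The resulting hydroxy aldehyde closes to lactol 15.

**Step 10** (bromodesilylation of an ester-deactivated allylsilane beside an enynal). The reaction may be slow or unselective. The fallback sets out from 18 and comes back at 21, skipping 19 and 20. The allylsilane is used directly as the nucleophile in an intramolecular Hosomi–Sakurai reaction (BF3·OEt2, CH2Cl2, −78 °C, high dilution). The Lewis-acid-bound enal plays the part of the farnesyl cation and the silyl group that of the proton lost from C13, and lactonisation follows on warming. Additions of 2-(alkoxycarbonyl)allylsilanes to activated aldehydes are the best documented reactions of this silane class. The price is weaker control of the 6,7 relationship. This fallback makes no new compound (F0).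

## Further compounds
F1 | step 11 | 8-O-triethylsilyl ether of 17 | O=C/C=C(/CO[Si](c1ccccc1)(c1ccccc1)C(C)(C)C)C#CC(O)[C@](C)(O[Si](CC)(CC)CC)C[C@@H](O[Si](CC)(CC)CC)/C=C(/C(=O)OC)C[Si](C)(C)C
F2 | step 11 | open-chain ynone (1-oxo, 8,10-bis-O-TES) | O=C/C=C(/CO[Si](c1ccccc1)(c1ccccc1)C(C)(C)C)C#CC(=O)[C@](C)(O[Si](CC)(CC)CC)C[C@@H](O[Si](CC)(CC)CC)/C=C(/C(=O)OC)C[Si](C)(C)C
F3 | step 11 | open-chain 8,10-dihydroxy ynone | O=C/C=C(/CO[Si](c1ccccc1)(c1ccccc1)C(C)(C)C)C#CC(=O)[C@](C)(O)C[C@@H](O)/C=C(/C(=O)OC)C[Si](C)(C)C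
F4 | step 11 | open-chain (10R)-furanone enal allylsilane with free (8R)-OH | O=C/C=C(/CO[Si](c1ccccc1)(c1ccccc1)C(C)(C)C)C1=CC(=O)[C@@](C)(C[C@@H](O)/C=C(/C(=O)OC)C[Si](C)(C)C)O1
F5 | step 11 | 8-O-trimethylsilyl ether of F4 | O=C/C=C(/CO[Si](c1ccccc1)(c1ccccc1)C(C)(C)C)C1=CC(=O)[C@@](C)(C[C@@H](O[Si](C)(C)C)/C=C(/C(=O)OC)C[Si](C)(C)C)O1
F6 | step 11 | open-chain furanone allylic bromide (Br on C7, epimers) | O=C/C=C(/CO[Si](c1ccccc1)(c1ccccc1)C(C)(C)C)C1=CC(=O)[C@@](C)(C[C@@H](O[Si](C)(C)C)C(Br)C(=C)C(=O)OC)O1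
F7 | step 11 | (E)-σ-allylchromium dichloride derived from F6 | O=C/C=C(/CO[Si](c1ccccc1)(c1ccccc1)C(C)(C)C)C1=CC(=O)[C@@](C)(C[C@@H](O[Si](C)(C)C)/C=C(/C[Cr](Cl)Cl)C(=O)OC)O1
F8 | step 11 | 8-O-trimethylsilyl ether of 24 | C=C1C(=O)O[C@@H]2/C=C(/CO[Si](c4ccccc4)(c4ccccc4)C(C)(C)C)C3=CC(=O)[C@@](C)(C[C@@H](O[Si](C)(C)C)[C@@H]12)O3
F9 | step 7 | (4R)-4-methyl-4-[(triethylsilyl)oxy]hex-5-enal | C=C[C@](C)(O[Si](CC)(CC)CC)CCC=O
F10 | step 7 | (2R,4R)-4-methyl-2-[(phenylamino)oxy]-4-[(triethylsilyl)oxy]hex-5-enal | C=C[C@](C)(O[Si](CC)(CC)CC)C[C@@H](ONc1ccccc1)C=O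
F11 | step 7 | methyl (2Z,4R,6R)-6-methyl-4-[(phenylamino)oxy]-6-[(triethylsilyl)oxy]-2-[(trimethylsilyl)methyl]octa-2,7-dienoate | C=C[C@](C)(O[Si](CC)(CC)CC)C[C@@H](ONc1ccccc1)/C=C(/C(=O)OC)C[Si](C)(C)C
F12 | step 7 | methyl (2Z,4R,6R)-4-hydroxy-6-methyl-6-[(triethylsilyl)oxy]-2-[(trimethylsilyl)methyl]octa-2,7-dienoate | C=C[C@](C)(O[Si](CC)(CC)CC)C[C@@H](O)/C=C(/C(=O)OC)C[Si](C)(C)C
F0 | step 10 | none | none
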